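**Retrosynthetic overview**
- The anisate is attached last by acylating the secondary allylic hydroxyl of a cis-1,3-diol. The tertiary ring-fusion hydroxyl needs no protection.
- Ring B (seven-membered) is opened at its trisubstituted C=C by ring-closing metathesis, giving a cyclopentane with cis vinyl-carbinol and 3-methylbut-3-enyl arms.
- Both arms come from one keto aldehyde: vinyl adds to the CHO group and the homoallyl group adds to the ring ketone.
- Ring A (five-membered) with its quaternary methyl centre comes from a stereospecific 1,2-acyl shift, a ring contraction of a 2,3-epoxycyclohexanone.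
- Key C–O step: catalytic dynamic kinetic asymmetric epoxidation of piperitone. The oxygen installed here ends up as the alkyl oxygen of the ester. Ring order: purchased six-membered ring, then ring A by contraction, then ring B by metathesis.

Assumption: the quinine-derived amine delivers the peroxide to the C3 face that leads to the (1S,6S)-epoxide; if the sense proves opposite, its quinidine-derived pseudoenantiomer is used under the same conditions.

**Step 1**
Reactants: 1 piperitone (commercial, racemic or (R)-enriched; the C6 centre is labile)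
Product: 2 (1S,3R,6S)-6-methyl-3-(propan-2-yl)-7-oxabicyclo[4.1.0]heptan-2-one (epoxide oxygen anti to isopropyl; methyl and isopropyl cis)
Conditions: 9-amino-9-deoxy-epi-quinine (10 mol %), CF3CO2H (20 mol %), 50% aq H2O2 (1.5 equiv), dioxane, 40 °C, 48 h
Reagents that add atoms: hydrogen peroxide, OO
Why: Proposed new method: a dynamic kinetic asymmetric Weitz–Scheffer epoxidation, in which the primary amine condenses with 1 to a ketiminium ion whose C6–H exchanges through the cross-conjugated dienamine (so both enantiomers of 1 interconvert), allylic 1,3-strain with the N-substituent holds the isopropyl group pseudoaxial, the quinuclidinium-bound hydroperoxide adds axially to C3 only on the face anti to that group (matched for the 6R iminium ion), and the β-peroxy enamine closes to the epoxide, fixing C1, C6 and C3 of 2 in one operation; the closest known reaction type is the amine-salt (iminium) catalysed asymmetric epoxidation of simple cyclic enones with H2O2, which has not been run as a dynamic kinetic resolution of an α'-stereolabile enone.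

**Step 2**
Reactants: 2 (1S,3R,6S)-6-methyl-3-(propan-2-yl)-7-oxabicyclo[4.1.0]heptan-2-one
Product: 3 (1R,3R)-1-methyl-2-oxo-3-(propan-2-yl)cyclopentane-1-carbaldehyde (methyl and isopropyl cis)
Conditions: BF3·OEt2 (20 mol %), toluene, 0 °C to rt, 30 min; water wash, no base
Reagents that add atoms: none
Why: Lewis-acid-promoted epoxy ketone rearrangement (Meinwald-type 1,2-acyl shift), in which BF3 opens the tertiary C–O bond and the ring acyl carbon migrates to its rear side with inversion, contracting the ring and converting the epoxide configuration into the quaternary centre, while the epoxide oxygen stays on the carbon that becomes the aldehyde.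

**Step 3**
Reactants: 3 (1R,3R)-1-methyl-2-oxo-3-(propan-2-yl)cyclopentane-1-carbaldehyde, 4 vinylmagnesium bromide, 5 4-bromo-2-methylbut-1-ene
Product: 8 (1S,2R,5R)-2-[(1S)-1-hydroxyprop-2-en-1-yl]-2-methyl-1-(3-methylbut-3-en-1-yl)-5-(propan-2-yl)cyclopentan-1-ol, via 3-methylbut-3-enylmagnesium bromide 6 (not isolated), via bromomagnesium aldolate 7 (not isolated)
Conditions: 4 (1.05 equiv), THF, −78 °C; then LaCl3·2LiCl (1.0 equiv) and 6 (2.5 equiv, from 5 and Mg turnings in THF), −78 to 0 °C; sat. aq NH4Cl
Reagents that add atoms: vinylmagnesium bromide, C=C[Mg]Br; 4-bromo-2-methylbut-1-ene, C=C(C)CCBr (used as its Grignard reagent, C=C(C)CC[Mg]Br)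
Why: Sequential Grignard 1,2-additions, in which the aldehyde reacts first under Felkin–Anh control (vinyl enters anti to the acyl carbon and past the methyl group rather than the ring CH2, giving the 1S carbinol) and the LaCl3-activated ketone is then attacked from the face opposite to the cis methyl and isopropyl groups, which places the tertiary hydroxyl cis to both.

**Step 4**
Reactants: 8 (1S,2R,5R)-2-[(1S)-1-hydroxyprop-2-en-1-yl]-2-methyl-1-(3-methylbut-3-en-1-yl)-5-(propan-2-yl)cyclopentan-1-ol
Product: 9 (3R,3aS,8S,8aR)-6,8a-dimethyl-3-(propan-2-yl)-2,3,4,5,8,8a-hexahydroazulene-3a,8(1H)-diol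
Conditions: second-generation Grubbs catalyst (5 mol %), 1,4-benzoquinone (10 mol %), CH2Cl2 (2 mM), reflux
Reagents that add atoms: none
Why: Ring-closing metathesis, in which the two alkenyl arms are cis on ring A so that the ruthenium carbene formed at the vinyl group closes on the 1,1-disubstituted alkene to the trisubstituted cycloheptene (ring B) with loss of ethene and without touching a stereocentre.

**Step 5**
Reactants: 9 (3R,3aS,8S,8aR)-6,8a-dimethyl-3-(propan-2-yl)-2,3,4,5,8,8a-hexahydroazulene-3a,8(1H)-diol, 10 4-methoxybenzoyl chloride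
Product: 11 (3R,3aS,8S,8aR)-3a-hydroxy-6,8a-dimethyl-3-(propan-2-yl)-1,2,3,3a,4,5,8,8a-octahydroazulen-8-yl 4-methoxybenzoate (CNP0158828.1)
Conditions: 10 (1.5 equiv), Et3N (3 equiv), DMAP (20 mol %), CH2Cl2, 0 °C to rt
Reagents that add atoms: 4-methoxybenzoyl chloride, COc1ccc(cc1)C(Cl)=O
Why: DMAP-catalysed acylation (nucleophilic catalysis), in which only the secondary allylic hydroxyl reacts because the tertiary ring-fusion hydroxyl is inert, and the C8–O bond is not broken, so its configuration is retained.

**Compound list**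
1 | piperitone, 3-methyl-6-(propan-2-yl)cyclohex-2-en-1-one | CC1=CC(=O)C(C(C)C)CC1 | starting material
2 | (1S,3R,6S)-6-methyl-3-(propan-2-yl)-7-oxabicyclo[4.1.0]heptan-2-one | CC(C)[C@H]1CC[C@]2(C)O[C@@H]2C1=O | intermediate
3 | (1R,3R)-1-methyl-2-oxo-3-(propan-2-yl)cyclopentane-1-carbaldehyde | O=C[C@@]1(C)CC[C@H](C(C)C)C1=O | intermediate
4 | vinylmagnesium bromide | C=C[Mg]Br | starting material
5 | 4-bromo-2-methylbut-1-ene | C=C(C)CCBr | starting material
6 | 3-methylbut-3-en-1-ylmagnesium bromide | C=C(C)CC[Mg]Br | intermediate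
7 | bromomagnesium alkoxide of (2R,5R)-2-[(1S)-1-hydroxyprop-2-en-1-yl]-2-methyl-5-(propan-2-yl)cyclopentan-1-one | C=C[C@H](O[Mg]Br)[C@@]1(C)CC[C@H](C(C)C)C1=O | intermediate
8 | (1S,2R,5R)-2-[(1S)-1-hydroxyprop-2-en-1-yl]-2-methyl-1-(3-methylbut-3-en-1-yl)-5-(propan-2-yl)cyclopentan-1-ol | C=C[C@H](O)[C@@]1(C)CC[C@H](C(C)C)[C@@]1(O)CCC(C)=C | intermediate
9 | (3R,3aS,8S,8aR)-6,8a-dimethyl-3-(propan-2-yl)-2,3,4,5,8,8a-hexahydroazulene-3a,8(1H)-diol | O[C@H]1C=C(C)CC[C@]2(O)[C@@H](C(C)C)CC[C@]12C | intermediate
10 | 4-methoxybenzoyl chloride | COc1ccc(cc1)C(Cl)=O | starting material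
11 | (3R,3aS,8S,8aR)-3a-hydroxy-6,8a-dimethyl-3-(propan-2-yl)-1,2,3,3a,4,5,8,8a-octahydroazulen-8-yl 4-methoxybenzoate | COc1ccc(C(=O)O[C@H]2C=C(C)CC[C@]3(O)[C@@H](C(C)C)CC[C@]23C)cc1 | target

**Total step count:** 5. **Longest linear sequence:** 5 (1 → 2 → 3 → 8 → 9 → 11).

**Steps most likely to fail**

*Step 1 (proposed new step).*
- Iminium formation at the α'-branched ketone may be slow.
- Racemisation of 1 may not keep pace with epoxidation.
- Product 2 may partly epimerise at C3.

The fallback uses known chemistry only. It sets out from 1 (natural (R)-(−) grade) and comes back at 2.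
- Luche reduction (NaBH4, CeCl3·7H2O, MeOH, 0 °C) is non-basic, so C6 is not racemised. Axial hydride attack gives (1R,6R)-3-methyl-6-(propan-2-yl)cyclohex-2-en-1-ol F1, with the hydroxyl trans to the isopropyl group. The cis isomer is removed by chromatography.
- Hydroxyl-directed epoxidation (VO(acac)2, t-BuOOH, toluene) delivers oxygen syn to the hydroxyl, and therefore anti to the isopropyl group. This gives (1R,2R,3R,6S)-6-methyl-3-(propan-2-yl)-7-oxabicyclo[4.1.0]heptan-2-ol F2.
- Dess–Martin periodinane oxidation then returns 2. Its optical purity equals that of the feedstock.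

*Step 3.*
- The methyl group and the ring CH2 flanking the aldehyde differ little in size, so the Felkin–Anh ratio at the carbinol may be modest.
- The ketone is very hindered.
- The aldolate 7 can undergo retro-aldol cleavage on warming.

The fallback sets the carbinol centre by ketone reduction on the rigid bicycle instead of by addition to the aldehyde. It sets out from 3 and comes back at 9.
- The additions are run without regard to selectivity. Compound 8 is carried on together with its epimer (1S,2R,5R)-2-[(1R)-1-hydroxyprop-2-en-1-yl]-2-methyl-1-(3-methylbut-3-en-1-yl)-5-(propan-2-yl)cyclopentan-1-ol F3.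
- Metathesis as in the main route gives 9 together with (3R,3aS,8R,8aR)-6,8a-dimethyl-3-(propan-2-yl)-2,3,4,5,8,8a-hexahydroazulene-3a,8(1H)-diol F4.
- MnO2 in CH2Cl2 converts both into the single enone (3R,3aS,8aS)-3a-hydroxy-6,8a-dimethyl-3-(propan-2-yl)-2,3,3a,4,5,8a-hexahydroazulen-8(1H)-one F5.
- Narasaka–Prasad reduction (Et2BOMe, NaBH4, THF/MeOH, −78 °C) ties the tertiary alkoxide and the carbonyl into a boron chelate. External hydride attacks from the face away from the chelate, giving the syn-1,3-diol 9.

*Step 4.*
- The vinyl group is neopentylic.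
- The free allylic alcohol can be isomerised to an ethyl ketone by ruthenium hydrides.
- The 1,3-diol can chelate the catalyst.

The fallback inverts the order of esterification and ring closure. It sets out from 8 and comes back at 11.
- Selective acylation of the secondary hydroxyl of 8 with 10 (Et3N, DMAP, CH2Cl2) gives (1S)-1-[(1R,2S,3R)-2-hydroxy-1-methyl-2-(3-methylbut-3-en-1-yl)-3-(propan-2-yl)cyclopentyl]prop-2-en-1-yl 4-methoxybenzoate F6.
- F6 can no longer isomerise or chelate. It is closed with the second-generation Hoveyda–Grubbs catalyst in toluene at 80 °C directly to 11.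

**Further compounds**
F1 | step 1 | (1R,6R)-3-methyl-6-(propan-2-yl)cyclohex-2-en-1-ol | CC1=C[C@H](O)[C@@H](C(C)C)CC1
F2 | step 1 | (1R,2R,3R,6S)-6-methyl-3-(propan-2-yl)-7-oxabicyclo[4.1.0]heptan-2-ol | CC(C)[C@H]1CC[C@]2(C)O[C@@H]2[C@@H]1O
F3 | step 3 | (1S,2R,5R)-2-[(1R)-1-hydroxyprop-2-en-1-yl]-2-methyl-1-(3-methylbut-3-en-1-yl)-5-(propan-2-yl)cyclopentan-1-ol | C=C[C@@H](O)[C@@]1(C)CC[C@H](C(C)C)[C@@]1(O)CCC(C)=C
F4 | step 3 | (3R,3aS,8R,8aR)-6,8a-dimethyl-3-(propan-2-yl)-2,3,4,5,8,8a-hexahydroazulene-3a,8(1H)-diol | O[C@@H]1C=C(C)CC[C@]2(O)[C@@H](C(C)C)CC[C@]12C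
F5 | step 3 | (3R,3aS,8aS)-3a-hydroxy-6,8a-dimethyl-3-(propan-2-yl)-2,3,3a,4,5,8a-hexahydroazulen-8(1H)-one | O=C1C=C(C)CC[C@]2(O)[C@@H](C(C)C)CC[C@]12C
F6 | step 4 | (1S)-1-[(1R,2S,3R)-2-hydroxy-1-methyl-2-(3-methylbut-3-en-1-yl)-3-(propan-2-yl)cyclopentyl]prop-2-en-1-yl 4-methoxybenzoate | C=C[C@H](OC(=O)c1ccc(OC)cc1)[C@@]1(C)CC[C@H](C(C)C)[C@@]1(O)CCC(C)=C
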